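## Retrosynthetic overview

1. Target 18 ⇐ aldehyde 16 in one operation: CrCl2-mediated intramolecular allylation (C6–C7) closes the ten-membered carbocycle, and the new C6 alkoxide translactonises a temporary six-membered lactone into the γ-lactone. Both target rings form here, and C6 and C7 are set.
2. 16 ⇐ diene ester 14 by ring-closing metathesis (temporary six-membered lactone through O9) and acetal hydrolysis.
3. 14 ⇐ enal 7 + chloropropenyl isovalerate 10 by catalytic asymmetric syn-γ-acyloxyallylation (C8–C9 bond, both stereocentres, isovalerate already on O8), then O9 acylation with acid 13.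
4. 7 ⇐ (S)-citronellal 1 (C4 stereocentre from the chiral pool): acetal, ozonolysis, Morita–Baylis–Hillman reaction with methyl acrylate, SN2' bromination, N-oxide oxidation.
5. Ring order: six-membered tether lactone first (step 9); then ten-membered ring and γ-lactone together (step 10), the tether lactone opening in the same step.

Atom labels used below follow the skeleton of 18: C6 lactone carbinol, C7 ring-fusion CH, C8 isovalerate carbon, C9 carbinol, C10 ester-bearing olefinic carbon, C1 olefinic CH, C4 methyl-bearing carbon, C11=C13 exocyclic methylene, C12 lactone carbonyl, C14 ester carbon.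

Assumption: the (R,R) salen ligand is taken to deliver the (8S,9S) adduct in step 7; if the sense is opposite, the (S,S) ligand is used with no other change.

## Route

Step 1
Reactants: 1 (S)-citronellal [(3S)-3,7-dimethyloct-6-enal]
Product: 2 (6S)-8,8-dimethoxy-2,6-dimethyloct-2-ene
Conditions: HC(OMe)3, MeOH, pyridinium p-toluenesulfonate (cat.), rt
Reagents that add atoms: trimethyl orthoformate, COC(OC)OC
Why: Acid-catalysed acetalisation masks the C6 aldehyde under conditions too mild for carbonyl-ene cyclisation, and the C4 stereocentre is not touched.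

Step 2
Reactants: 2 (6S)-8,8-dimethoxy-2,6-dimethyloct-2-ene
Product: 3 (4S)-6,6-dimethoxy-4-methylhexanal
Conditions: O3, CH2Cl2, −78 °C; then Me2S, −78 °C to rt
Reagents that add atoms: ozone, O=[O+][O-]
Why: Ozonolysis with reductive work-up cleaves the only olefin to the C1 aldehyde while the acetal is inert.

Step 3
Reactants: 3 (4S)-6,6-dimethoxy-4-methylhexanal; 4 methyl acrylate
Product: 5 methyl (6S)-3-hydroxy-8,8-dimethoxy-6-methyl-2-methylideneoctanoate (both C3 epimers)
Conditions: 1,4-diazabicyclo[2.2.2]octane (0.5 equiv), neat 4 (3 equiv), MeOH (1 equiv), rt, 4 d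
Reagents that add atoms: none
Why: The Morita–Baylis–Hillman reaction joins C1 to C10 and brings in C14 and the future C9; the carbinol configuration is irrelevant because it is erased in step 4.

Step 4
Reactants: 5 methyl (6S)-3-hydroxy-8,8-dimethoxy-6-methyl-2-methylideneoctanoate
Product: 6 methyl (2Z,6S)-2-(bromomethyl)-8,8-dimethoxy-6-methyloct-2-enoate
Conditions: N-bromosuccinimide, Me2S, CH2Cl2, 0 °C to rt
Reagents that add atoms: N-bromosuccinimide, O=C1CCC(=O)N1Br
Why: Corey–Kim-type activation of the allylic alcohol and SN2' bromide delivery give the thermodynamically preferred trisubstituted enoate with the chain trans to CO2Me, which is the C1=C10 geometry of the target.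

Step 5
Reactants: 6 methyl (2Z,6S)-2-(bromomethyl)-8,8-dimethoxy-6-methyloct-2-enoate
Product: 7 methyl (2E,6S)-2-formyl-8,8-dimethoxy-6-methyloct-2-enoate
Conditions: N-methylmorpholine N-oxide (3 equiv), 4 Å molecular sieves, MeCN, 0 °C to rt
Reagents that add atoms: N-methylmorpholine N-oxide, C[N+]1([O-])CCOCC1
Why: Kornblum-type N-oxide oxidation (SN2 at the primary allylic bromide, then elimination) gives the C9 aldehyde with the olefin geometry retained.

Step 6
Reactants: 8 acrolein; 9 3-methylbutanoyl chloride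
Product: 10 3-chloroprop-1-en-1-yl 3-methylbutanoate (E/Z mixture)
Conditions: ZnCl2 (2 mol %), CH2Cl2, −20 °C to rt
Reagents that add atoms: none
Why: Lewis-acid-catalysed conjugate addition of the acyl chloride to acrolein gives the γ-acyloxyallyl chloride; the E/Z ratio does not matter because both isomers give the same allylchromium.

Step 7
Reactants: 7 methyl (2E,6S)-2-formyl-8,8-dimethoxy-6-methyloct-2-enoate; 10 3-chloroprop-1-en-1-yl 3-methylbutanoate
Product: 12 methyl (2E,6S)-2-[(1S,2S)-1-hydroxy-2-(3-methylbutanoyloxy)but-3-en-1-yl]-8,8-dimethoxy-6-methyloct-2-enoate, via trimethylsilyl ether 11 (not isolated)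
Conditions: CrCl3 (10 mol %), (R,R)-N,N'-bis(3,5-di-tert-butylsalicylidene)cyclohexane-1,2-diamine (10 mol %), Et3N (20 mol %), Mn powder (3 equiv), Me3SiCl (1.5 equiv), MeCN, rt; then citric acid (cat.), MeOH, 0 °C
Reagents that add atoms: none
Why: The catalytic asymmetric Nozaki–Hiyama γ-acyloxyallylation adds 1,2 to the aldehyde with syn selectivity typical of salen–chromium allyl species, the ligand fixing 8S and 9S; O8 arrives already bearing the isovalerate, and in-situ silylation of O9 blocks acyl migration.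

Step 8
Reactants: 12 methyl (2E,6S)-2-[(1S,2S)-1-hydroxy-2-(3-methylbutanoyloxy)but-3-en-1-yl]-8,8-dimethoxy-6-methyloct-2-enoate; 13 2-(bromomethyl)prop-2-enoic acid
Product: 14 methyl (2E,6S)-2-[(1S,2S)-1-{[2-(bromomethyl)prop-2-enoyl]oxy}-2-(3-methylbutanoyloxy)but-3-en-1-yl]-8,8-dimethoxy-6-methyloct-2-enoate
Conditions: N,N'-dicyclohexylcarbodiimide (1.3 equiv), 4-(dimethylamino)pyridine (5 mol %), CH2Cl2, 0 °C
Reagents that add atoms: none
Why: Steglich esterification places the C11–C13 unit on O9 as a temporary tether; low catalyst loading and 0 °C limit attack on the allylic bromide and acyl migration, and no stereocentre is involved.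

Step 9
Reactants: 14 methyl (2E,6S)-2-[(1S,2S)-1-{[2-(bromomethyl)prop-2-enoyl]oxy}-2-(3-methylbutanoyloxy)but-3-en-1-yl]-8,8-dimethoxy-6-methyloct-2-enoate
Product: 16 methyl (2E,6S)-2-[(2S,3S)-5-(bromomethyl)-3-(3-methylbutanoyloxy)-6-oxo-3,6-dihydro-2H-pyran-2-yl]-6-methyl-8-oxooct-2-enoate, via lactone acetal 15 (not isolated)
Conditions: Hoveyda–Grubbs second-generation catalyst RuCl2(H2IMes)(=CH-C6H4-2-OiPr) (5 mol %), CH2Cl2 (0.01 M), 40 °C; then 1 M aq HCl, THF, rt
Reagents that add atoms: water, O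
Why: Ring-closing metathesis of the acrylate with the C7 vinyl group closes the six-membered unsaturated lactone (the trisubstituted enoate is inert), locking C8 trans to the CH2Br arm across C7=C11; aqueous acid then unmasks the C6 aldehyde.

Step 10
Reactants: 16 methyl (2E,6S)-2-[(2S,3S)-5-(bromomethyl)-3-(3-methylbutanoyloxy)-6-oxo-3,6-dihydro-2H-pyran-2-yl]-6-methyl-8-oxooct-2-enoate
Product: 18 methyl (3aS,4S,5S,6E,10S,11aR)-5-hydroxy-10-methyl-3-methylidene-4-(3-methylbutanoyloxy)-2-oxo-2,3,3a,4,5,8,9,10,11,11a-decahydrocyclodeca[b]furan-6-carboxylate (CNP0544142.1), via bridged hydroxy lactone 17 (not isolated)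
Conditions: CrCl2 (8 equiv), THF/DMF 4:1, syringe-pump addition (final 0.002 M), rt; then aq NH4Cl
Reagents that add atoms: none
Why: Proposed new method: divalent chromium inserts into the allylic C–Br bond and the allylchromium adds through C7 (SE2') to the C6 aldehyde in a closed chair transition state, with the ring-locked C8 equatorial (anti adduct, H6/H7 trans) and approach anti to the pseudoaxial C8 isovalerate (sets 7S, hence 6R), closing the ten-membered ring; the C6 alkoxide then attacks C12 (5-exo) so the strained bridged six-membered lactone translactonises to the trans-fused γ-lactone and frees O9–H; the closest known chemistry is the CrCl2-mediated macrocyclising allylation of ω-formyl allylic bromides to germacrane rings and metal-mediated allylation with 3-(bromomethyl)furan-2(5H)-ones.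

## Compound list

1 | (S)-citronellal, (3S)-3,7-dimethyloct-6-enal | C[C@@H](CCC=C(C)C)CC=O | starting material
2 | (6S)-8,8-dimethoxy-2,6-dimethyloct-2-ene | C[C@@H](CCC=C(C)C)CC(OC)OC | intermediate
3 | (4S)-6,6-dimethoxy-4-methylhexanal | C[C@@H](CCC=O)CC(OC)OC | intermediate
4 | methyl acrylate | C=CC(=O)OC | starting material
5 | methyl (6S)-3-hydroxy-8,8-dimethoxy-6-methyl-2-methylideneoctanoate (both C3 epimers) | C[C@@H](CCC(O)C(=C)C(=O)OC)CC(OC)OC | intermediate
6 | methyl (2Z,6S)-2-(bromomethyl)-8,8-dimethoxy-6-methyloct-2-enoate | C[C@@H](CC/C=C(/C(=O)OC)CBr)CC(OC)OC | intermediate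
7 | methyl (2E,6S)-2-formyl-8,8-dimethoxy-6-methyloct-2-enoate | C[C@@H](CC/C=C(/C(=O)OC)C=O)CC(OC)OC | intermediate
8 | acrolein | C=CC=O | starting material
9 | 3-methylbutanoyl chloride | CC(C)CC(=O)Cl | starting material
10 | 3-chloroprop-1-en-1-yl 3-methylbutanoate (E/Z mixture) | CC(C)CC(=O)OC=CCCl | intermediate
11 | methyl (2E,6S)-8,8-dimethoxy-6-methyl-2-[(1S,2S)-2-(3-methylbutanoyloxy)-1-(trimethylsilyloxy)but-3-en-1-yl]oct-2-enoate (not isolated) | C[C@@H](CC/C=C(/C(=O)OC)[C@H](O[Si](C)(C)C)[C@@H](OC(=O)CC(C)C)C=C)CC(OC)OC | intermediate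
12 | methyl (2E,6S)-2-[(1S,2S)-1-hydroxy-2-(3-methylbutanoyloxy)but-3-en-1-yl]-8,8-dimethoxy-6-methyloct-2-enoate | C[C@@H](CC/C=C(/C(=O)OC)[C@H](O)[C@@H](OC(=O)CC(C)C)C=C)CC(OC)OC | intermediate
13 | 2-(bromomethyl)prop-2-enoic acid | C=C(CBr)C(=O)O | starting material
14 | methyl (2E,6S)-2-[(1S,2S)-1-{[2-(bromomethyl)prop-2-enoyl]oxy}-2-(3-methylbutanoyloxy)but-3-en-1-yl]-8,8-dimethoxy-6-methyloct-2-enoate | C[C@@H](CC/C=C(/C(=O)OC)[C@H](OC(=O)C(=C)CBr)[C@@H](OC(=O)CC(C)C)C=C)CC(OC)OC | intermediate
15 | methyl (2E,6S)-2-[(2S,3S)-5-(bromomethyl)-3-(3-methylbutanoyloxy)-6-oxo-3,6-dihydro-2H-pyran-2-yl]-8,8-dimethoxy-6-methyloct-2-enoate (not isolated) | C[C@@H](CC/C=C(/C(=O)OC)[C@@H]1OC(=O)C(CBr)=C[C@@H]1OC(=O)CC(C)C)CC(OC)OC | intermediate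
16 | methyl (2E,6S)-2-[(2S,3S)-5-(bromomethyl)-3-(3-methylbutanoyloxy)-6-oxo-3,6-dihydro-2H-pyran-2-yl]-6-methyl-8-oxooct-2-enoate | C[C@@H](CC/C=C(/C(=O)OC)[C@@H]1OC(=O)C(CBr)=C[C@@H]1OC(=O)CC(C)C)CC=O | intermediate
17 | bridged hydroxy lactone (4S,6R,7S,8S,9S): ten-membered carbocycle with free C6–OH, C8 isovalerate, C11=C13 methylene and C12 still bound to O9 (six-membered lactone bridging C7 and C9); formed as its chromium alkoxide, written as the alcohol (not isolated) | C=C1C(=O)O[C@H]2/C(C(=O)OC)=C\CC[C@H](C)C[C@@H](O)[C@H]1[C@@H]2OC(=O)CC(C)C | intermediate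
18 | methyl (3aS,4S,5S,6E,10S,11aR)-5-hydroxy-10-methyl-3-methylidene-4-(3-methylbutanoyloxy)-2-oxo-2,3,3a,4,5,8,9,10,11,11a-decahydrocyclodeca[b]furan-6-carboxylate | C=C1C(=O)O[C@@H]2C[C@@H](C)CC/C=C(/C(=O)OC)[C@H](O)[C@@H](OC(=O)CC(C)C)[C@@H]12 | target

## Step count and risk

Total steps: 10. Longest linear sequence: 9 (steps 1–5 and 7–10; step 6 makes reagent 10).

Most likely to fail:

Step 10. The allylchromium carries the C8 isovalerate aligned with the allyl π system in the productive conformer, so reductive 1,4-elimination to a 2-pyranone can compete with the slow macrocyclisation. The bridged transition state is also strained, and oligomerisation is possible. The fallback sets out from 16 and returns at 18. Pd2(dba)3-catalysed borylation with bis(pinacolato)diboron (toluene, 50 °C) converts the allylic bromide into the allylboronate aldehyde F7. Heating F7 at 0.002 M in toluene (80 °C, Sc(OTf)3 10 mol %) effects intramolecular allylboration through the same closed chair, and the boron allyl cannot expel the carboxylate reductively. Work-up with camphorsulfonic acid cleaves the borate and lets the C6 hydroxyl translactonise to give 18.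

Step 7. On this electron-poor, branched enal the syn/anti ratio and ee may be modest, and Mn with silyl chloride may cause reductive side reactions. The fallback sets out from 7 and returns at 14. Allyl 4-methoxybenzyl ether is lithiated (sec-BuLi, THF, −78 °C) and converted with Ipc2BOMe and BF3·OEt2 into the (Z)-γ-alkoxyallyl-diisopinocampheylborane, using the Ipc enantiomer that gives 8S,9S. Addition to 7 and ethanolamine work-up give the PMB-ether alcohol F1. Esterification with 13 as in step 8 gives the PMB-ether bromomethylacrylate F2. DDQ (CH2Cl2, pH 7 buffer, 0 °C) gives the C8 alcohol F3, which is acylated at once with 9 (pyridine, CH2Cl2, −20 °C) to give 14.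

Step 9. The 2-(bromomethyl)acrylate and the allylic-ester olefin are both slow metathesis partners, and the allylic bromide may shorten catalyst life. The fallback sets out from 12 and returns at 15. Acylation of O9 with acryloyl chloride (iPr2NEt, CH2Cl2, −40 °C) gives the acrylate F4. Ring-closing metathesis of this unhindered acrylate with the same catalyst gives the unsubstituted lactone F5. Morita–Baylis–Hillman hydroxymethylation (aq. formaldehyde, imidazole, THF/H2O, rt) gives the hydroxymethyl lactone F6. Appel bromination (CBr4, PPh3, CH2Cl2, 0 °C) gives 15, which is hydrolysed to 16 as in step 9.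

Further compounds

F1 | step 7 | PMB-ether alcohol: methyl (2E,6S)-2-[(1S,2S)-1-hydroxy-2-(4-methoxybenzyloxy)but-3-en-1-yl]-8,8-dimethoxy-6-methyloct-2-enoate | C[C@@H](CC/C=C(/C(=O)OC)[C@H](O)[C@@H](OCc1ccc(OC)cc1)C=C)CC(OC)OC
F2 | step 7 | PMB-ether bromomethylacrylate: methyl (2E,6S)-2-[(1S,2S)-1-{[2-(bromomethyl)prop-2-enoyl]oxy}-2-(4-methoxybenzyloxy)but-3-en-1-yl]-8,8-dimethoxy-6-methyloct-2-enoate | C[C@@H](CC/C=C(/C(=O)OC)[C@H](OC(=O)C(=C)CBr)[C@@H](OCc1ccc(OC)cc1)C=C)CC(OC)OC
F3 | step 7 | C8 alcohol: methyl (2E,6S)-2-[(1S,2S)-1-{[2-(bromomethyl)prop-2-enoyl]oxy}-2-hydroxybut-3-en-1-yl]-8,8-dimethoxy-6-methyloct-2-enoate | C[C@@H](CC/C=C(/C(=O)OC)[C@H](OC(=O)C(=C)CBr)[C@@H](O)C=C)CC(OC)OC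
F4 | step 9 | acrylate: methyl (2E,6S)-8,8-dimethoxy-6-methyl-2-[(1S,2S)-2-(3-methylbutanoyloxy)-1-(prop-2-enoyloxy)but-3-en-1-yl]oct-2-enoate | C[C@@H](CC/C=C(/C(=O)OC)[C@H](OC(=O)C=C)[C@@H](OC(=O)CC(C)C)C=C)CC(OC)OC
F5 | step 9 | unsubstituted lactone: methyl (2E,6S)-8,8-dimethoxy-6-methyl-2-[(2S,3S)-3-(3-methylbutanoyloxy)-6-oxo-3,6-dihydro-2H-pyran-2-yl]oct-2-enoate | C[C@@H](CC/C=C(/C(=O)OC)[C@@H]1OC(=O)C=C[C@@H]1OC(=O)CC(C)C)CC(OC)OC
F6 | step 9 | hydroxymethyl lactone: methyl (2E,6S)-2-[(2S,3S)-5-(hydroxymethyl)-3-(3-methylbutanoyloxy)-6-oxo-3,6-dihydro-2H-pyran-2-yl]-8,8-dimethoxy-6-methyloct-2-enoate | C[C@@H](CC/C=C(/C(=O)OC)[C@@H]1OC(=O)C(CO)=C[C@@H]1OC(=O)CC(C)C)CC(OC)OC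
F7 | step 10 | allylboronate aldehyde: methyl (2E,6S)-6-methyl-2-[(2S,3S)-3-(3-methylbutanoyloxy)-6-oxo-5-[(4,4,5,5-tetramethyl-1,3,2-dioxaborolan-2-yl)methyl]-3,6-dihydro-2H-pyran-2-yl]-8-oxooct-2-enoate | C[C@@H](CC/C=C(/C(=O)OC)[C@@H]1OC(=O)C(CB2OC(C)(C)C(C)(C)O2)=C[C@@H]1OC(=O)CC(C)C)CC=O
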